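## Retrosynthetic overview
1. The Z alkene comes from syn semi-reduction of a conjugated enyne. The enyne comes from Sonogashira coupling of an ethynyl macrolactam with (R,E)-1-iodopent-1-en-3-ol, whose carbinol centre is set by CBS reduction.
2. The only ring, the 13-membered lactam, is closed once, by amide C–N bond formation from the open-chain amino acid.
3. Key disconnection: the ring N1–C2 bond at the stereocentre. It is made from a racemic β-acetoxy alkynoate and a primary amine by an enantioconvergent copper-catalysed propargylic amination (new).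
4. The amine comes from N-Boc-1,3-diaminopropane, N-(4-bromobutyl)phthalimide and Ac2O. The acetate comes from tert-butyl acetate, 3-(trimethylsilyl)propynal and Ac2O. The iodide comes from propionyl chloride and acetylene.

Assumption: the facial sense of the copper–pybox catalyst on this new substrate class is not known in advance. The two enantiomers of Ph-pybox are equally available; the one that gives the (R)-amine, as judged from the first run, is used.

## Route

Step 1
Reactants: 1 tert-butyl (3-aminopropyl)carbamate; 2 N-(4-bromobutyl)phthalimide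
Product: 4 tert-butyl (3-{N-[4-(1,3-dioxoisoindolin-2-yl)butyl]acetamido}propyl)carbamate, via secondary amine 3 (not isolated)
Conditions: 1 (2 equiv), K2CO3, MeCN, 60 °C, 16 h; then Ac2O, rt, 2 h
Reagents that add atoms: acetic anhydride, CC(=O)OC(C)=O
Why: SN2 N-alkylation of the primary amine (used in excess to hold back dialkylation) is followed by N-acetylation of the only basic nitrogen in the same flask; no stereocentre is formed.

Step 2
Reactants: 4 tert-butyl (3-{N-[4-(1,3-dioxoisoindolin-2-yl)butyl]acetamido}propyl)carbamate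
Product: 5 tert-butyl {3-[N-(4-aminobutyl)acetamido]propyl}carbamate
Conditions: N2H4·H2O, EtOH, reflux, 3 h
Reagents that add atoms: none
Why: Ing–Manske hydrazinolysis (Gabriel synthesis) frees the primary amine, while the Boc carbamate and the tertiary acetamide are inert to hydrazine.

Step 3
Reactants: 6 tert-butyl acetate; 7 3-(trimethylsilyl)prop-2-ynal
Product: 10 rac-tert-butyl 3-acetoxy-5-(trimethylsilyl)pent-4-ynoate, via lithium enolate 8 (not isolated), via lithium aldolate 9 (not isolated)
Conditions: LDA, THF, −78 °C; then 7, −78 °C, 30 min; then Ac2O, −78 → 0 °C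
Reagents that add atoms: acetic anhydride, CC(=O)OC(C)=O
Why: Acetate aldol addition of a lithium ester enolate to a non-enolisable ynal (1,2-addition) is followed by O-acylation of the aldolate in the same flask; the new centre is left racemic because step 4 is enantioconvergent.

Step 4
Reactants: 10 rac-tert-butyl 3-acetoxy-5-(trimethylsilyl)pent-4-ynoate; 5 tert-butyl {3-[N-(4-aminobutyl)acetamido]propyl}carbamate
Product: 12 tert-butyl (R)-3-{[4-(N-{3-[(tert-butoxycarbonyl)amino]propyl}acetamido)butyl]amino}pent-4-ynoate, via terminal alkyne 11 (not isolated)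
Conditions: [Cu(MeCN)4]PF6 (10 mol %), Ph-pybox (12 mol %, whichever enantiomer delivers the (R)-amine), KF (20 mol %), iPr2NEt (2 equiv), 5 (1.2 equiv), MeOH (0.4 M), −10 °C, Ar, 24 h
Reagents that add atoms: none
Why: Proposed new method: enantioconvergent copper-catalysed propargylic amination of a racemic β-acetoxy-β-ethynyl ester with an unhindered primary alkylamine; fluoride in methanol frees terminal alkyne 11, the monovalent copper–pybox acetylide expels acetate to give a planar copper allenylidene common to both enantiomers of 11, and amine 5 attacks its γ-carbon from the face left open by the C2-symmetric ligand, which forms the C–N bond and sets the (R) centre; the tert-butyl ester, the weak base, the low temperature and the high amine concentration are chosen so that capture by nitrogen outruns loss of the α-proton to the enyne; the closest known reaction type is the copper–pybox asymmetric propargylic amination of 1-aryl and simple 1-alkyl propargylic esters with anilines and secondary amines, including its desilylative variant with C-silylated esters, which has not been shown for a substrate with an ester β to the leaving group or for the primary amine of a polyamine chain.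

Step 5
Reactants: 12 tert-butyl (R)-3-{[4-(N-{3-[(tert-butoxycarbonyl)amino]propyl}acetamido)butyl]amino}pent-4-ynoate
Product: 14 (R)-9-acetyl-2-ethynyl-1,5,9-triazacyclotridecan-4-one, via amino acid 13 (not isolated)
Conditions: TFA/CH2Cl2 1:1, rt, 2 h, evaporate with PhMe; then FDPP (pentafluorophenyl diphenylphosphinate, 2 equiv), iPr2NEt (8 equiv), MeCN/DMF 9:1, 1 mM (syringe pump, 12 h), rt
Reagents that add atoms: none
Why: Acidolysis removes the Boc group and the tert-butyl ester together, and high-dilution macrolactamisation through the pentafluorophenyl ester acylates the unhindered primary amine rather than the α-branched secondary amine, leaving the stereocentre untouched.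

Step 6
Reactants: 15 propionyl chloride; 16 acetylene
Product: 17 (E)-1-chloropent-1-en-3-one
Conditions: AlCl3 (1.1 equiv), HC≡CH (bubbled), CH2Cl2, 0 °C → rt; ice/HCl; distil
Reagents that add atoms: none
Why: Friedel–Crafts-type chloroacylation of acetylene gives the β-chlorovinyl ketone, which equilibrates to the E isomer on work-up and distillation.

Step 7
Reactants: 17 (E)-1-chloropent-1-en-3-one
Product: 18 (E)-1-iodopent-1-en-3-one
Conditions: NaI (2 equiv), acetone, reflux, 3 h, dark
Reagents that add atoms: sodium iodide, [Na+].[I-]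
Why: Vinylogous Finkelstein exchange by conjugate addition–elimination is driven by precipitation of NaCl and keeps the E geometry.

Step 8
Reactants: 18 (E)-1-iodopent-1-en-3-one
Product: 19 (R,E)-1-iodopent-1-en-3-ol
Conditions: (S)-Me-CBS oxazaborolidine (10 mol %), BH3·SMe2 (0.7 equiv), THF, −30 °C; MeOH, aqueous work-up
Reagents that add atoms: none
Why: In this Corey–Bakshi–Shibata reduction the iodovinyl group acts as the large substituent and ethyl as the small one, so the (S)-catalyst delivers hydride to give the (R)-carbinol.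

Step 9
Reactants: 14 (R)-9-acetyl-2-ethynyl-1,5,9-triazacyclotridecan-4-one; 19 (R,E)-1-iodopent-1-en-3-ol
Product: 20 (R)-9-acetyl-2-[(3E,5R)-5-hydroxyhept-3-en-1-yn-1-yl]-1,5,9-triazacyclotridecan-4-one
Conditions: Pd(PPh3)4 (5 mol %), CuI (10 mol %), piperidine (3 equiv), THF, rt, Ar
Reagents that add atoms: none
Why: Sonogashira coupling keeps the E geometry of the vinyl iodide and tolerates free NH, OH and amides; any C2 epimer left from step 4 is now a diastereomer and is removed by chromatography.

Step 10
Reactants: 20 (R)-9-acetyl-2-[(3E,5R)-5-hydroxyhept-3-en-1-yn-1-yl]-1,5,9-triazacyclotridecan-4-one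
Product: 21 (R)-9-acetyl-2-[(1Z,3E,5R)-5-hydroxyhepta-1,3-dien-1-yl]-1,5,9-triazacyclotridecan-4-one (target)
Conditions: Zn(Cu/Ag), MeOH/H2O 1:1, 35 °C, 12 h, dark; filter, mildly basic work-up
Reagents that add atoms: none
Why: Boland reduction delivers two hydrogens syn to the conjugated triple bond only, giving the Z alkene while leaving the E alkene, both stereocentres and all heteroatom groups unchanged.

## Compound list
1 | tert-butyl (3-aminopropyl)carbamate | CC(C)(C)OC(=O)NCCCN | starting material
2 | N-(4-bromobutyl)phthalimide | O=C1c2ccccc2C(=O)N1CCCCBr | starting material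
3 | tert-butyl (3-{[4-(1,3-dioxoisoindolin-2-yl)butyl]amino}propyl)carbamate | CC(C)(C)OC(=O)NCCCNCCCCN1C(=O)c2ccccc2C1=O | intermediate
4 | tert-butyl (3-{N-[4-(1,3-dioxoisoindolin-2-yl)butyl]acetamido}propyl)carbamate | CC(C)(C)OC(=O)NCCCN(C(C)=O)CCCCN1C(=O)c2ccccc2C1=O | intermediate
5 | tert-butyl {3-[N-(4-aminobutyl)acetamido]propyl}carbamate | CC(C)(C)OC(=O)NCCCN(C(C)=O)CCCCN | intermediate
6 | tert-butyl acetate | CC(=O)OC(C)(C)C | starting material
7 | 3-(trimethylsilyl)prop-2-ynal | C[Si](C)(C)C#CC=O | starting material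
8 | lithium enolate of tert-butyl acetate | [Li+].C=C([O-])OC(C)(C)C | intermediate
9 | lithium aldolate, racemic (lithium 1-tert-butoxy-1-oxo-5-(trimethylsilyl)pent-4-yn-3-olate) | [Li+].[O-]C(CC(=O)OC(C)(C)C)C#C[Si](C)(C)C | intermediate
10 | rac-tert-butyl 3-acetoxy-5-(trimethylsilyl)pent-4-ynoate | CC(=O)OC(CC(=O)OC(C)(C)C)C#C[Si](C)(C)C | intermediate
11 | rac-tert-butyl 3-acetoxypent-4-ynoate | CC(=O)OC(CC(=O)OC(C)(C)C)C#C | intermediate
12 | tert-butyl (R)-3-{[4-(N-{3-[(tert-butoxycarbonyl)amino]propyl}acetamido)butyl]amino}pent-4-ynoate | C#C[C@H](NCCCCN(C(C)=O)CCCNC(=O)OC(C)(C)C)CC(=O)OC(C)(C)C | intermediate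
13 | (R)-3-({4-[N-(3-aminopropyl)acetamido]butyl}amino)pent-4-ynoic acid (handled as its TFA salt) | C#C[C@H](NCCCCN(C(C)=O)CCCN)CC(=O)O | intermediate
14 | (R)-9-acetyl-2-ethynyl-1,5,9-triazacyclotridecan-4-one | C#C[C@H]1CC(=O)NCCCN(C(C)=O)CCCCN1 | intermediate
15 | propionyl chloride | CCC(=O)Cl | starting material
16 | acetylene | C#C | starting material
17 | (E)-1-chloropent-1-en-3-one | CCC(=O)/C=C/Cl | intermediate
18 | (E)-1-iodopent-1-en-3-one | CCC(=O)/C=C/I | intermediate
19 | (R,E)-1-iodopent-1-en-3-ol | CC[C@@H](O)/C=C/I | intermediate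
20 | (R)-9-acetyl-2-[(3E,5R)-5-hydroxyhept-3-en-1-yn-1-yl]-1,5,9-triazacyclotridecan-4-one | CC[C@@H](O)/C=C/C#C[C@H]1CC(=O)NCCCN(C(C)=O)CCCCN1 | intermediate
21 | (R)-9-acetyl-2-[(1Z,3E,5R)-5-hydroxyhepta-1,3-dien-1-yl]-1,5,9-triazacyclotridecan-4-one | CC[C@@H](O)/C=C/C=C\[C@H]1CC(=O)NCCCN(C(C)=O)CCCCN1 | target

## Step count and risks
Total step count: 10.
Longest linear sequence: 6 (steps 1, 2, 4, 5, 9, 10).

**Step 4 (the new reaction).**
- Risks: the copper allenylidene may lose its α-proton to give the conjugated enyne ester, which then takes up the amine without stereocontrol. The unhindered alkylamine may bind copper. The ee may be only moderate.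
- The fallback uses known, stereospecific chemistry. It sets out from 7 and 5 and comes back at 14.
- Aldehyde 7 is combined with ketene, made in the flask from acetyl chloride and iPr2NEt. The catalyst is O-trimethylsilylquinine or O-trimethylsilylquinidine (10 mol %, whichever gives the S lactone) with LiClO4, in CH2Cl2/Et2O at −78 °C. This catalytic asymmetric acyl halide–aldehyde cyclocondensation gives (S)-4-[(trimethylsilyl)ethynyl]oxetan-2-one F1.
- Amine 5 is sulfonylated with 2-nitrobenzenesulfonyl chloride and Et3N to tert-butyl {3-[N-(4-{[(2-nitrophenyl)sulfonyl]amino}butyl)acetamido]propyl}carbamate F2.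
- The sodium salt of F2 (NaHMDS, DMF, 0 °C → rt) opens F1 at C4 by SN2 alkyl–oxygen cleavage with inversion. The lactone geometry blocks β-elimination. The product is (R)-3-{[4-(N-{3-[(tert-butoxycarbonyl)amino]propyl}acetamido)butyl][(2-nitrophenyl)sulfonyl]amino}-5-(trimethylsilyl)pent-4-ynoic acid F3.
- TFA gives (R)-3-{(4-[N-(3-aminopropyl)acetamido]butyl)[(2-nitrophenyl)sulfonyl]amino}-5-(trimethylsilyl)pent-4-ynoic acid F4.
- FDPP and iPr2NEt at 1 mM give (R)-9-acetyl-1-[(2-nitrophenyl)sulfonyl]-2-[(trimethylsilyl)ethynyl]-1,5,9-triazacyclotridecan-4-one F5.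
- PhSH and K2CO3 in DMF, then MeOH, remove the sulfonyl and the C-silyl groups to give 14.

**Step 5 (macrolactamisation with a free secondary amine).**
- Risks: oligomerisation, acylation at the secondary nitrogen, or loss of that nitrogen by β-elimination from the activated ester.
- The fallback masks the nitrogen as a non-basic, turn-inducing sulfonamide before ring closure. It sets out from 12 and comes back at 14.
- 12 is treated with 2-nitrobenzenesulfonyl chloride, Et3N and DMAP in CH2Cl2. This gives tert-butyl (R)-3-{[4-(N-{3-[(tert-butoxycarbonyl)amino]propyl}acetamido)butyl][(2-nitrophenyl)sulfonyl]amino}pent-4-ynoate F6.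
- TFA gives (R)-3-{(4-[N-(3-aminopropyl)acetamido]butyl)[(2-nitrophenyl)sulfonyl]amino}pent-4-ynoic acid F7.
- FDPP and iPr2NEt at 1 mM give (R)-9-acetyl-2-ethynyl-1-[(2-nitrophenyl)sulfonyl]-1,5,9-triazacyclotridecan-4-one F8.
- PhSH and K2CO3 in DMF give 14.

**Step 10 (semi-reduction).**
- Risks: incomplete conversion, over-reduction of the diene, or erosion of the Z geometry.
- The fallback builds the Z alkene before the diene is joined, so no reduction is needed. It sets out from 14 (with 19) and comes back at 21.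
- Z-selective trans-hydroboration of 14 uses pinacolborane, [Rh(cod)Cl]2 (1.5 mol %), P(iPr)3 (6 mol %) and Et3N in cyclohexane/THF at rt. It gives (R)-9-acetyl-2-[(Z)-2-(4,4,5,5-tetramethyl-1,3,2-dioxaborolan-2-yl)ethenyl]-1,5,9-triazacyclotridecan-4-one F9.
- Suzuki–Miyaura coupling of F9 with 19 (PdCl2(dppf) 5 mol %, aqueous K3PO4, THF, rt) keeps both alkene geometries and gives 21 directly.

Further compounds
F1 | step 4 | (S)-4-[(trimethylsilyl)ethynyl]oxetan-2-one | C[Si](C)(C)C#C[C@@H]1CC(=O)O1
F2 | step 4 | tert-butyl {3-[N-(4-{[(2-nitrophenyl)sulfonyl]amino}butyl)acetamido]propyl}carbamate | CC(C)(C)OC(=O)NCCCN(C(C)=O)CCCCNS(=O)(=O)c1ccccc1[N+](=O)[O-]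
F3 | step 4 | (R)-3-{[4-(N-{3-[(tert-butoxycarbonyl)amino]propyl}acetamido)butyl][(2-nitrophenyl)sulfonyl]amino}-5-(trimethylsilyl)pent-4-ynoic acid | C[Si](C)(C)C#C[C@H](N(CCCCN(C(C)=O)CCCNC(=O)OC(C)(C)C)S(=O)(=O)c1ccccc1[N+](=O)[O-])CC(=O)O
F4 | step 4 | (R)-3-{(4-[N-(3-aminopropyl)acetamido]butyl)[(2-nitrophenyl)sulfonyl]amino}-5-(trimethylsilyl)pent-4-ynoic acid | C[Si](C)(C)C#C[C@H](N(CCCCN(C(C)=O)CCCN)S(=O)(=O)c1ccccc1[N+](=O)[O-])CC(=O)O
F5 | step 4 | (R)-9-acetyl-1-[(2-nitrophenyl)sulfonyl]-2-[(trimethylsilyl)ethynyl]-1,5,9-triazacyclotridecan-4-one | C[Si](C)(C)C#C[C@H]1CC(=O)NCCCN(C(C)=O)CCCCN1S(=O)(=O)c2ccccc2[N+](=O)[O-]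
F6 | step 5 | tert-butyl (R)-3-{[4-(N-{3-[(tert-butoxycarbonyl)amino]propyl}acetamido)butyl][(2-nitrophenyl)sulfonyl]amino}pent-4-ynoate | C#C[C@H](N(CCCCN(C(C)=O)CCCNC(=O)OC(C)(C)C)S(=O)(=O)c1ccccc1[N+](=O)[O-])CC(=O)OC(C)(C)C
F7 | step 5 | (R)-3-{(4-[N-(3-aminopropyl)acetamido]butyl)[(2-nitrophenyl)sulfonyl]amino}pent-4-ynoic acid | C#C[C@H](N(CCCCN(C(C)=O)CCCN)S(=O)(=O)c1ccccc1[N+](=O)[O-])CC(=O)O
F8 | step 5 | (R)-9-acetyl-2-ethynyl-1-[(2-nitrophenyl)sulfonyl]-1,5,9-triazacyclotridecan-4-one | C#C[C@H]1CC(=O)NCCCN(C(C)=O)CCCCN1S(=O)(=O)c2ccccc2[N+](=O)[O-]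
F9 | step 10 | (R)-9-acetyl-2-[(Z)-2-(4,4,5,5-tetramethyl-1,3,2-dioxaborolan-2-yl)ethenyl]-1,5,9-triazacyclotridecan-4-one | CC1(C)OB(/C=C\[C@H]2CC(=O)NCCCN(C(C)=O)CCCCN2)OC1(C)C
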